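Multiply each catalyst charge by its hours before reading any left-handed product.

| flask | left-handed substrate | right-handed substrate | reagent | free catalyst | added ligand | temperature | remark | time |
|---|---|---|---|---|---|---|---|---|
| east | 0.38 M | 0.38 M | 0.57 M | 5.9 mM | 13 mM | 19 °C | run made earlier |  |
| west | 0.38 M | 0.38 M | 0.57 M | 9.2 mM | 13 mM | 60 °C | run made earlier |  |
| north-west | 0.38 M | 0.38 M | 0.28 M | 4.2 mM | 13 mM | 19 °C | run made earlier |  |
| noon | 0.38 M | 0.38 M | 0.570 M | 4.2 mM | 13 mM | 75 °C |  | 15 h |
| midnight | 0.38 M | 0.38 M | 0.570 M | 4.2 mM | 13 mM | 50 °C |  | 15 h |
| autumn | 0.38 M | 0.38 M | 0.570 M | 4.2 mM | 13 mM | 0 °C |  | 15 h |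
| summer | 0.38 M | 0.38 M | 0.570 M | 4.2 mM | 13 mM | 25 °C |  | 15 h |

| run | time / h | left-handed product / % | left-handed substrate / % |
|---|---|---|---|
| east | 10.0 | 4.3 | 46.1 |
| east | 30.0 | 7.2 | 43.0 |
| east | 50.0 | 7.5 | 42.1 |
| east | 72.0 | 9.5 | 40.6 |
| east | 120 | 10.5 | 39.2 |
| east | 144 | 11.4 | 39.7 |
| east | 192 | 11.3 | 38.3 |
| west | 1.33 | 7.9 | 42.1 |
| west | 4.00 | 11.5 | 38.9 |
| west | 6.00 | 13.1 | 37.3 |
| west | 10.0 | 14.6 | 35.9 |
| west | 15.0 | 14.6 | 34.9 |
| west | 20.0 | 16.1 | 33.8 |
| west | 25.0 | 16.5 | 33.6 |
| north-west | 40.0 | 3.0 | 47.3 |
| north-west | 72.0 | 4.3 | 46.0 |
| north-west | 120 | 4.9 | 44.6 |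
| north-west | 144 | 5.8 | 44.7 |
| north-west | 192 | 5.9 | 43.9 |

(each reading ± 0.3 percentage points)

- free catalyst is single-handed; left-handed substrate and right-handed substrate are mirror images of each other, charged as a racemate, each of them at the stated concentration
- the numbers in the tables scatter by 0.3 percentage points (one standard deviation)

- the flask that comes out highest in amount of left-handed product, in percent of the left-handed substrate and right-handed substrate together charged, or "all alike" when all lie within 1.5 percentage points (noon / midnight / autumn / summer / all alike)
- left-handed product at the end, in percent of the left-handed substrate and right-handed substrate together charged, noon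
- left-handed product at the end, in percent of the left-handed substrate and right-handed substrate together charged, midnight
- left-handed product at the end, in percent of the left-handed substrate and right-handed substrate together charged, autumn
- left-handed product at the end, in percent of the left-handed substrate and right-handed substrate together charged, summer

Does a flask stop, or merely slow? The west run gains 1.9 percentage points of left-handed product between 15.0 h and 25.0 h, with 33.6% of the charge still left-handed substrate, so that run has not stopped by its last reading.

Suppose the catalyst is lost by meeting itself, a second-order deactivation. Its loss then goes with its square and the product's rate with its first power, so dividing one by the other removes time. At fixed temperature, reagent, substrate and added ligand, the runs should then lie on one curve. Noon, midnight, autumn and summer stand at 0.0829 h of it: catalyst charged as a fraction of both substrates together, times hours, our catalyst clock.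

Does the clock hold? At 19 °C, the north-west run reads 1.06 h at 192 h and the east run 1.12 h at 144 h. These two differ in reagent as well, and their product readings stand in a ratio of 0.518, close to their reagent ratio of 0.491, as expected if the height of the curve goes with the reagent.

Where, then, do the runs stand at our clock? The west run reaches it at 6.85 h, and its readings give 13.4%. The east run reaches it at 10.7 h and gives 4.40%. So the hotter run stands higher, and noon is the hottest flask. A straight line in temperature carries us to an estimate of 16.7% for noon, the flask we name as highest.

The forecast, holding that “the catalyst dies after a limited number of turnovers”, names noon too, with noon 7.1%, midnight 6%, autumn 1.4% and summer 3.8%, so its noon lies lower than ours.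

The flasks give noon 16.6%, midnight 11.0%, autumn 1.25% and summer 5.29%, so noon comes out highest, against our 16.7%.

    reagent + free catalyst + left-handed substrate → free catalyst + left-handed product (k = 0.00391 /M²/s, Ea = 64.0 kJ/mol)
    2 free catalyst → spent catalyst (k = 0.0250 /M/s, Ea = 67.0 kJ/mol)
    free catalyst + added ligand ⇌ idle complex, settled at all times (K = 89.3 /M, ΔH = 17.0 kJ/mol)
    reagent + free catalyst + right-handed substrate → free catalyst + right-handed product (k = 0.00222 /M²/s, Ea = 68.0 kJ/mol)
    (constants at 25 °C)

At its end, noon holds 97.1% of its catalyst as spent catalyst and keeps 67% of its left-handed substrate. Ten times the hours puts noon at 0.829 h on the clock, where it reads 22.3% after 150 h, a gain of 5.7 points.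

Autumn repeated at 25 °C keeps the clock at 0.0829 h, so our line between the east and west readings gives 5.72%. The computed flask gives 5.29%.

The data stem from a simulated flask on assumed constants, and the scatter is random.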